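**Strategy.** The bicyclo[3.2.1]oct-3-ene-2,8-dione is opened at C1–C2 and at C7–aryl. In the cyclopentanone ring (C1, C5, C6, C7, C8) the C7 aryl sits β and C1 α to the C8 ketone, and C2 is an acyl group on C1: a conjugate addition/Claisen retron. In one operation an aryl cuprate adds to a trans-4-aryl-5-alkylcyclopent-2-enone and the regiodefined enolate acylates a Weinreb amide in the side chain on C5, closing the six- and seven-membered rings and setting C7 and C1. The monocyclic precursor comes from a three-component coupling on (R)-4-silyloxycyclopentenone; the C3–C4 alkene is installed afterwards, where only one enolization is geometrically possible.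

Key step: step 7

Remark: locants C1–C8 are those of the target bicyclooctenedione; TBSO = tert-butyldimethylsilyloxy (chosen so that the last step is a mild fluoride cleavage); the side-chain methine made in step 4 (later C4) is carried as both epimers because step 8 removes it.

**Step 1**
Reactants: 1 5-bromobenzene-1,3-diol
Product: 2 1-bromo-3,5-bis(TBSO)benzene
Conditions: TBSCl (2.4 equiv), imidazole (5 equiv), DMF, 0 °C to rt
Reagents that add atoms: tert-butyldimethylsilyl chloride, CC(C)(C)[Si](C)(C)Cl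
Why: Standard silylation of both phenols should give an aryl bromide that tolerates magnesium insertion and cuprate chemistry and is unmasked by fluoride at the end.

**Step 2**
Reactants: 3 4-(TBSO)benzaldehyde; 4 (triphenylphosphoranylidene)acetaldehyde
Product: 5 (E)-3-[4-(TBSO)phenyl]prop-2-enal
Conditions: toluene, 80 °C
Reagents that add atoms: none
Why: Wittig olefination with the stabilized formylmethylene ylide should give the (E)-enal, the aryl silyl ether being inert under these neutral conditions.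

**Step 3**
Reactants: 5 (E)-3-[4-(TBSO)phenyl]prop-2-enal; 6 2,2-dimethyl-1,3-dioxane-4,6-dione (Meldrum's acid)
Product: 7 2,2-dimethyl-5-[(2E)-3-{4-(TBSO)phenyl}prop-2-en-1-ylidene]-1,3-dioxane-4,6-dione
Conditions: piperidinium acetate (10 mol%), CH2Cl2, 4 Å molecular sieves, rt
Reagents that add atoms: none
Why: Knoevenagel condensation of the enal with the C–H acid should give the dienylidene Meldrum's acid, a strongly electrophilic Michael acceptor in which the (E)-styryl bond is kept.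

**Step 4**
Reactants: 2 1-bromo-3,5-bis(TBSO)benzene; 8 (R)-4-(TBSO)cyclopent-2-en-1-one; 7 dienylidene Meldrum's acid
Product: 11 5-[(2E)-1-{(1R,2S,3R)-2-[3,5-bis(TBSO)phenyl]-3-(TBSO)-5-oxocyclopentyl}-3-[4-(TBSO)phenyl]prop-2-en-1-yl]-2,2-dimethyl-1,3-dioxane-4,6-dione (side-chain epimers), via aryl Grignard reagent 9 (not isolated), via magnesium enolate 10 (not isolated)
Conditions: 2, Mg turnings, THF, 50 °C; then CuBr·SMe2 (10 mol%), 8, THF, −78 to −40 °C; then 7, −78 to −20 °C; cold 1 M HCl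
Reagents that add atoms: none
Why: Copper-catalysed 1,4-addition of the aryl Grignard reagent anti to the silyloxy group sets the aryl-bearing carbon (later C6), and the regiodefined magnesium enolate should add to the β-carbon of acceptor 7 anti to the new aryl group (three-component conjugate addition–Michael trapping), which sets the trans relationship at the later C5, the side-chain methine forming as both epimers.

**Step 5**
Reactants: 11 Michael adduct
Product: 12 (4E)-3-{(1R,2S,3R)-2-[3,5-bis(TBSO)phenyl]-3-(TBSO)-5-oxocyclopentyl}-N-methoxy-N-methyl-5-[4-(TBSO)phenyl]pent-4-enamide (C3 epimers)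
Conditions: MeONHMe (3 equiv), toluene, 85 °C, sealed tube
Reagents that add atoms: N,O-dimethylhydroxylamine, CNOC
Why: Aminolysis of the Meldrum's acid ring with loss of acetone, followed by thermal decarboxylation of the malonamic acid (decarboxylative amidation), should turn the acidic dioxanedione into the CH2C(=O)N(OMe)Me unit without touching the ring stereocenters or the silyl ethers.

**Step 6**
Reactants: 12 Weinreb amide
Product: 13 (4E)-3-{(1R,5S)-5-[3,5-bis(TBSO)phenyl]-2-oxocyclopent-3-en-1-yl}-N-methoxy-N-methyl-5-[4-(TBSO)phenyl]pent-4-enamide (C3 epimers)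
Conditions: DBU (1.5 equiv), CH2Cl2, 0 °C, short reaction time; pH 7 buffer
Reagents that add atoms: none
Why: E1cB elimination of silanolate from the β-silyloxy ketone, as in the conversion of E-type into A-type prostaglandins, should unveil the cyclopent-2-enone while the two remaining trans ring stereocenters are kept, the brief low-temperature exposure limiting alkene migration.

**Step 7**
Reactants: 13 enone amide; 14 (4-bromophenoxy)(tert-butyl)dimethylsilane
Product: 19 (1R,5R,6S,7S)-6-[3,5-bis(TBSO)phenyl]-7-[4-(TBSO)phenyl]-4-{(E)-2-[4-(TBSO)phenyl]ethenyl}bicyclo[3.2.1]octane-2,8-dione (C4 epimers), via aryllithium 15 (not isolated), via lithium diarylcuprate 16 (not isolated), via lithium enolate 17 (not isolated), via tetrahedral adduct 18 (not isolated)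
Conditions: 14 (3 equiv), t-BuLi (6 equiv), Et2O, −78 °C; CuI (1.5 equiv), −40 °C; then 13, THF, −78 to 0 °C; sat. aq. NH4Cl
Reagents that add atoms: none
Why: The lithium diarylcuprate 16 adds 1,4 to the enone of 13 at the later C7, and the lithium enolate 17, generated regiospecifically at C1, attacks the N-methoxy-N-methylamide carbonyl of the neighbouring side chain to give the chelated tetrahedral adduct 18, which releases the C2 ketone only on quench, so the non-enolizable bridged 1,3-diketone never meets a nucleophilic alkoxide. The closest known reaction type is the conjugate addition–Dieckmann (Claisen) cyclization of enones tethered to carboxylic acid derivatives, a Michael-initiated ring closure. The six-membered ring, and with it the seven-membered ring, closes in a 6-(enolendo)-exo-trig mode. C7 is controlled by the C6 aryl group, which sends the cuprate to the opposite face (trans-diaryl), and C1 is controlled by the tether: the acyl chain on C5 is trans to the C6 aryl and reaches the enolate only from its own face, so the bridge ends up cis to the new C7 aryl (7-endo) as in the target. The step needs chemoselectivity (enone before amide, secured because such amides are inert to cuprates), C- instead of O-acylation (an amide does not transfer its acyl group to oxygen) and freedom from proton shuffling, secured by the saturated side chain in which no C–H is more acidic than the ketone α-positions.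

**Step 8**
Reactants: 19 bicyclic diketone
Product: 20 (1R,5S,6S,7S)-6-[3,5-bis(TBSO)phenyl]-7-[4-(TBSO)phenyl]-4-{(E)-2-[4-(TBSO)phenyl]ethenyl}bicyclo[3.2.1]oct-3-ene-2,8-dione
Conditions: IBX (2 equiv), 4-methoxypyridine N-oxide (2 equiv), DMSO, rt
Reagents that add atoms: none
Why: IBX dehydrogenation of the C2 ketone should run only toward C3–C4, because C1 is a bridgehead whose enol is geometrically forbidden and the C8 ketone has no enolizable hydrogen, so the conjugated dienone forms regiospecifically and the epimeric C4 center is erased.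

**Step 9**
Reactants: 20 tetrakis-silyl ether
Product: 21 (1R,5S,6S,7S)-6-(3,5-dihydroxyphenyl)-7-(4-hydroxyphenyl)-4-[(E)-2-(4-hydroxyphenyl)ethenyl]bicyclo[3.2.1]oct-3-ene-2,8-dione (CNP0288448.1)
Conditions: HF·pyridine, THF/pyridine, 0 °C to rt
Reagents that add atoms: none
Why: Fluoride cleavage of the four aryl silyl ethers under mildly acidic, non-nucleophilic conditions should free the phenols without retro-Claisen opening of the bridged 1,3-diketone or epimerization.

**Compound list**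

1 | 5-bromobenzene-1,3-diol | Oc1cc(O)cc(Br)c1 | starting material
2 | 1-bromo-3,5-bis(TBSO)benzene | Brc1cc(O[Si](C)(C)C(C)(C)C)cc(O[Si](C)(C)C(C)(C)C)c1 | intermediate
3 | 4-(TBSO)benzaldehyde | O=Cc1ccc(O[Si](C)(C)C(C)(C)C)cc1 | starting material
4 | (triphenylphosphoranylidene)acetaldehyde | O=CC=P(c1ccccc1)(c1ccccc1)c1ccccc1 | starting material
5 | (E)-3-[4-(TBSO)phenyl]prop-2-enal | O=C/C=C/c1ccc(O[Si](C)(C)C(C)(C)C)cc1 | intermediate
6 | 2,2-dimethyl-1,3-dioxane-4,6-dione (Meldrum's acid) | CC1(C)OC(=O)CC(=O)O1 | starting material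
7 | 2,2-dimethyl-5-[(2E)-3-{4-(TBSO)phenyl}prop-2-en-1-ylidene]-1,3-dioxane-4,6-dione | CC1(C)OC(=O)C(=C/C=C/c2ccc(O[Si](C)(C)C(C)(C)C)cc2)C(=O)O1 | intermediate
8 | (R)-4-(TBSO)cyclopent-2-en-1-one | O=C1C=C[C@H](O[Si](C)(C)C(C)(C)C)C1 | starting material
9 | [3,5-bis(TBSO)phenyl]magnesium bromide | Br[Mg]c1cc(O[Si](C)(C)C(C)(C)C)cc(O[Si](C)(C)C(C)(C)C)c1 | intermediate (not isolated)
10 | bromomagnesium (3S,4R)-3-[3,5-bis(TBSO)phenyl]-4-(TBSO)cyclopent-1-en-1-olate | Br[Mg]OC1=C[C@@H](c2cc(O[Si](C)(C)C(C)(C)C)cc(O[Si](C)(C)C(C)(C)C)c2)[C@H](O[Si](C)(C)C(C)(C)C)C1 | intermediate (not isolated)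
11 | 5-[(2E)-1-{(1R,2S,3R)-2-[3,5-bis(TBSO)phenyl]-3-(TBSO)-5-oxocyclopentyl}-3-[4-(TBSO)phenyl]prop-2-en-1-yl]-2,2-dimethyl-1,3-dioxane-4,6-dione, side-chain epimers | CC1(C)OC(=O)C(C(/C=C/c2ccc(O[Si](C)(C)C(C)(C)C)cc2)[C@H]3C(=O)C[C@@H](O[Si](C)(C)C(C)(C)C)[C@@H]3c4cc(O[Si](C)(C)C(C)(C)C)cc(O[Si](C)(C)C(C)(C)C)c4)C(=O)O1 | intermediate
12 | (4E)-3-{(1R,2S,3R)-2-[3,5-bis(TBSO)phenyl]-3-(TBSO)-5-oxocyclopentyl}-N-methoxy-N-methyl-5-[4-(TBSO)phenyl]pent-4-enamide, C3 epimers | CON(C)C(=O)CC(/C=C/c1ccc(O[Si](C)(C)C(C)(C)C)cc1)[C@H]2C(=O)C[C@@H](O[Si](C)(C)C(C)(C)C)[C@@H]2c3cc(O[Si](C)(C)C(C)(C)C)cc(O[Si](C)(C)C(C)(C)C)c3 | intermediate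
13 | (4E)-3-{(1R,5S)-5-[3,5-bis(TBSO)phenyl]-2-oxocyclopent-3-en-1-yl}-N-methoxy-N-methyl-5-[4-(TBSO)phenyl]pent-4-enamide, C3 epimers | CON(C)C(=O)CC(/C=C/c1ccc(O[Si](C)(C)C(C)(C)C)cc1)[C@H]2C(=O)C=C[C@@H]2c3cc(O[Si](C)(C)C(C)(C)C)cc(O[Si](C)(C)C(C)(C)C)c3 | intermediate
14 | (4-bromophenoxy)(tert-butyl)dimethylsilane | Brc1ccc(O[Si](C)(C)C(C)(C)C)cc1 | starting material
15 | [4-(TBSO)phenyl]lithium | [Li]c1ccc(O[Si](C)(C)C(C)(C)C)cc1 | intermediate (not isolated)
16 | lithium bis[4-(TBSO)phenyl]cuprate | [Li+].CC(C)(C)[Si](C)(C)Oc1ccc([Cu-]c2ccc(O[Si](C)(C)C(C)(C)C)cc2)cc1 | intermediate (not isolated)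
17 | lithium enolate of the 1,4-adduct (3,4-trans, 4,5-trans cyclopent-1-en-1-olate carrying the amide side chain) | CON(C)C(=O)CC(/C=C/c1ccc(O[Si](C)(C)C(C)(C)C)cc1)[C@H]2C(O[Li])=C[C@@H](c3ccc(O[Si](C)(C)C(C)(C)C)cc3)[C@@H]2c4cc(O[Si](C)(C)C(C)(C)C)cc(O[Si](C)(C)C(C)(C)C)c4 | intermediate (not isolated)
18 | lithium alkoxide of the C2 N-methoxy-N-methyl hemiaminal (bicyclic tetrahedral adduct) | CON(C)C1(O[Li])CC(/C=C/c2ccc(O[Si](C)(C)C(C)(C)C)cc2)[C@H]3C(=O)[C@@H]1[C@@H](c4ccc(O[Si](C)(C)C(C)(C)C)cc4)[C@@H]3c5cc(O[Si](C)(C)C(C)(C)C)cc(O[Si](C)(C)C(C)(C)C)c5 | intermediate (not isolated)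
19 | (1R,5R,6S,7S)-6-[3,5-bis(TBSO)phenyl]-7-[4-(TBSO)phenyl]-4-{(E)-2-[4-(TBSO)phenyl]ethenyl}bicyclo[3.2.1]octane-2,8-dione, C4 epimers | O=C1CC(/C=C/c2ccc(O[Si](C)(C)C(C)(C)C)cc2)[C@H]3C(=O)[C@@H]1[C@@H](c4ccc(O[Si](C)(C)C(C)(C)C)cc4)[C@@H]3c5cc(O[Si](C)(C)C(C)(C)C)cc(O[Si](C)(C)C(C)(C)C)c5 | intermediate
20 | (1R,5S,6S,7S)-6-[3,5-bis(TBSO)phenyl]-7-[4-(TBSO)phenyl]-4-{(E)-2-[4-(TBSO)phenyl]ethenyl}bicyclo[3.2.1]oct-3-ene-2,8-dione | O=C1C=C(/C=C/c2ccc(O[Si](C)(C)C(C)(C)C)cc2)[C@H]3C(=O)[C@@H]1[C@@H](c4ccc(O[Si](C)(C)C(C)(C)C)cc4)[C@@H]3c5cc(O[Si](C)(C)C(C)(C)C)cc(O[Si](C)(C)C(C)(C)C)c5 | intermediate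
21 | (1R,5S,6S,7S)-6-(3,5-dihydroxyphenyl)-7-(4-hydroxyphenyl)-4-[(E)-2-(4-hydroxyphenyl)ethenyl]bicyclo[3.2.1]oct-3-ene-2,8-dione | O=C1C=C(/C=C/c2ccc(O)cc2)[C@H]2C(=O)[C@@H]1[C@@H](c1ccc(O)cc1)[C@@H]2c1cc(O)cc(O)c1 | target

**Step count.** Total: 9 steps. Longest linear sequence: 8 steps (3 to 21 through steps 2 to 9).

**Steps most likely to fail**

1. Step 7. The C1 enolate may be protonated or may equilibrate before it acylates the amide, so that only the open 1,4-adduct is recovered, or the cuprate may attack the face syn to the C6 aryl group. The fallback sets out from 13 (with cuprate 16 from 14) and returns at 19. The conjugate addition is run in the presence of TMSCl so that the C1 enolate is captured as the trimethylsilyl enol ether F1. i-Bu2AlH at −78 °C then reduces the N-methoxy-N-methylamide to the aldehyde F2 while the ketone stays masked. BF3·OEt2 at −78 °C closes the C1–C2 bond by an intramolecular Mukaiyama aldol addition to the β-hydroxy ketone F3 (both carbinol epimers), and Dess–Martin periodinane oxidises F3 to 19.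

2. Step 4. The enolate may be trapped incompletely, the acceptor may be attacked at its δ-carbon instead of the β-carbon, or residual aryl metal may be transferred to the acceptor. The fallback sets out from 2 and 8 and returns at 11. The copper-catalysed Grignard addition is quenched with TMSCl to give the isolable silyl enol ether F4. F4 is then added to 7 under Lewis acid activation of the acceptor (Sc(OTf)3 cat., CH2Cl2, −78 °C, Mukaiyama–Michael addition), which keeps basic enolate and organometallic species away from the acceptor, and aqueous work-up gives 11.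

3. Step 6. The amidine base may move the ring alkene into conjugation with the C6 aryl group, with loss of the ring stereocenters, or may cleave aryl silyl ethers. The fallback sets out from 12 and returns at 13. The secondary alkyl silyl ether is cleaved selectively under acid (camphorsulfonic acid cat., MeOH/CH2Cl2, 0 °C; the aryl silyl ethers are the more acid-stable) to the β-hydroxy ketone F5. MsCl/Et3N at −20 °C gives the mesylate F6, which eliminates in the same flask to 13 under a base weaker than DBU.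

**Further compounds**

F1 | step 7 | trimethylsilyl enol ether of the 1,4-adduct (amide side chain retained) | CON(C)C(=O)CC(/C=C/c1ccc(O[Si](C)(C)C(C)(C)C)cc1)[C@H]2C(O[Si](C)(C)C)=C[C@@H](c3ccc(O[Si](C)(C)C(C)(C)C)cc3)[C@@H]2c4cc(O[Si](C)(C)C(C)(C)C)cc(O[Si](C)(C)C(C)(C)C)c4
F2 | step 7 | aldehyde from reduction of the amide of F1 | O=CCC(/C=C/c1ccc(O[Si](C)(C)C(C)(C)C)cc1)[C@H]2C(O[Si](C)(C)C)=C[C@@H](c3ccc(O[Si](C)(C)C(C)(C)C)cc3)[C@@H]2c4cc(O[Si](C)(C)C(C)(C)C)cc(O[Si](C)(C)C(C)(C)C)c4
F3 | step 7 | (1R,5R,6S,7S)-2-hydroxy-6-[3,5-bis(TBSO)phenyl]-7-[4-(TBSO)phenyl]-4-{(E)-2-[4-(TBSO)phenyl]ethenyl}bicyclo[3.2.1]octan-8-one, C2 and C4 epimers | OC1CC(/C=C/c2ccc(O[Si](C)(C)C(C)(C)C)cc2)[C@H]3C(=O)[C@@H]1[C@@H](c4ccc(O[Si](C)(C)C(C)(C)C)cc4)[C@@H]3c5cc(O[Si](C)(C)C(C)(C)C)cc(O[Si](C)(C)C(C)(C)C)c5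
F4 | step 4 | (3S,4R)-3-[3,5-bis(TBSO)phenyl]-4-(TBSO)-1-(trimethylsilyloxy)cyclopent-1-ene | C[Si](C)(C)OC1=C[C@@H](c2cc(O[Si](C)(C)C(C)(C)C)cc(O[Si](C)(C)C(C)(C)C)c2)[C@H](O[Si](C)(C)C(C)(C)C)C1
F5 | step 6 | (4E)-3-{(1R,2S,3R)-2-[3,5-bis(TBSO)phenyl]-3-hydroxy-5-oxocyclopentyl}-N-methoxy-N-methyl-5-[4-(TBSO)phenyl]pent-4-enamide, C3 epimers | CON(C)C(=O)CC(/C=C/c1ccc(O[Si](C)(C)C(C)(C)C)cc1)[C@H]2C(=O)C[C@@H](O)[C@@H]2c3cc(O[Si](C)(C)C(C)(C)C)cc(O[Si](C)(C)C(C)(C)C)c3
F6 | step 6 | methanesulfonate of F5 | CON(C)C(=O)CC(/C=C/c1ccc(O[Si](C)(C)C(C)(C)C)cc1)[C@H]2C(=O)C[C@@H](OS(C)(=O)=O)[C@@H]2c3cc(O[Si](C)(C)C(C)(C)C)cc(O[Si](C)(C)C(C)(C)C)c3
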